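How much target can the flask make in the run, when every turnover spends one dissolved gas and the gas has to cross in from the gas phase?

substrate 2.0 mM; gas phase 0.40 mM (held); catalyst 11 µM; time 2.0 min

1. how much target there is at 2.0 min, in percent of the substrate charged
2. the change that raises the amount of target at 2.0 min, in percent of the substrate charged most ("none" if none brings more than 2 percentage points) (blue / amber / teal / none)
3. amount of target at 2.0 min, in percent of the substrate charged, after amber

- blue: doubling the transfer coefficient of step 3, all else as stated
- amber: doubling the amount of catalyst, all else as stated
- teal: doubling the saturation concentration of gas phase, all else as stated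

- at the start none of the gas is dissolved
- run time (flask): 2.0 min

    substrate + dissolved gas + catalyst → catalyst + target (k1 = 4.9 × 10⁶ M⁻² s⁻¹)
    substrate ⇌ dormant form (K2 = 0.34, k2 = 0.083 s⁻¹)
    gas phase ⇌ dissolved gas, rate k3*(csat - [dissolved gas]) (k3 = 0.043 s⁻¹, csat = 0.40 mM)

I count turnovers as fractions of the substrate charged. Into a solution kept empty, transfer delivers 103% by 2.0 min. In the real flask that supply is paid out as target, as gas standing dissolved, and as transfer lost to gas already dissolved.

Substrate and dormant form relax with a half-life of 2.12 s, far shorter than the run, so 74.6% of what is left stays free. Call the pull, 1.87, the rate constant at which catalyst takes up dissolved gas with the full charge present and that free share of it counted, divided by the transfer coefficient; it is a Damköhler number.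

With x the part left, free and dormant together, the lost transfer is ln(1/x) divided by the pull. I take dissolved gas as its saturation, 20.0% of the charge, divided by one plus pull times x. If half is converted, this ledger pays out 55.8%, more than supposed, so I commit to the midpoint, 52.9%.

The forecast gives 53%, 66% after amber, and teal as best, saying “The run is partly limited by gas transfer”.

The simulation gives 52.7% for the flask, 65.9% after amber, and teal as best: 30 percentage points, more than blue's 15 points or amber's 13 points.

In the flask at 2.00 min, dissolved gas stands at 0.204 mM, half of saturation. The neighbour flask holds 0.027 mM of catalyst, so its pull is 4.59. Supposing a third left there, the ledger pays out 71.4%, more than supposed, and the midpoint is 69.0%. The neighbour flask holds 69.4% target at 2.00 min, with 22.5% substrate and 8.13% dormant form.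

The rate constants are invented, and the outcome is calculated.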